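**Plan**

- Core numbering: C1 (bridgehead next to the lactone carbonyl C2), O3, C4 (syringyl CH), C5 (bridgehead), C6H2, O7, C8 (guaiacyl CH). Enabling feature: C6 of the tetrahydrofuran ring sits on C5, next to C1, so a C1–C6 bond makes a cyclopropane fused to the lactone ring; with a second carbonyl group on C1 this strained bond can be opened and can take up the C8=O7 carbonyl group of a vanillin ether.
- Retrosynthesis: silyl ethers on both phenols and a CO2Me group on C1; cut C1–C8 and O7–C6 (tetrahydrofuran ring) to the cyclopropane-fused lactone and O-silyl vanillin; cut C1–C5 and C1–C6 (cyclopropane and lactone ring together) to an allyl diazomalonate; cut the ester C–O bond and the C4–vinyl bond to methyl malonyl chloride, vinyl Grignard reagent and O-silyl syringaldehyde.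
- Forward: vinylation, enzymatic resolution, malonylation and diazo transfer; the lactone ring and the cyclopropane close in one carbenoid step; the key step opens the cyclopropane and closes the tetrahydrofuran ring; dealkoxycarbonylation and desilylation finish.
- Stereochemistry: C4 from the lipase resolution; C5 from the C4-directed cyclopropanation; C8 and the cis ring fusion from the key annulation; C1–H from protonation of a bicycle that can only be cis-fused.

Key step: step 8

Assumption: the lipase follows Kazlauskas' rule with the 4-silyloxy-3,5-dimethoxyphenyl group as the large and vinyl as the medium substituent, so the (R)-alcohol is acetylated and the (S)-alcohol is left behind.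

**Route**

Step 1
Reactants: 1 syringaldehyde (4-hydroxy-3,5-dimethoxybenzaldehyde)
Product: 2 3,5-dimethoxy-4-(triisopropylsilyloxy)benzaldehyde
Conditions: TIPSCl, imidazole, DMF, 25 to 40 °C
Reagents that add atoms: chlorotriisopropylsilane (TIPSCl), CC(C)[Si](Cl)(C(C)C)C(C)C
Why: Imidazole-promoted silylation of the acidic phenol gives an aryl silyl ether that should survive the Grignard, amine base, carbenoid, Lewis acid and hot chloride steps and fall to fluoride at the end.

Step 2
Reactants: 2 3,5-dimethoxy-4-(triisopropylsilyloxy)benzaldehyde; 3 vinylmagnesium bromide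
Product: 4 rac-1-[3,5-dimethoxy-4-(triisopropylsilyloxy)phenyl]prop-2-en-1-ol
Conditions: THF, −78 to 0 °C; aqueous NH4Cl work-up
Reagents that add atoms: none
Why: Grignard 1,2-addition to a non-enolisable aryl aldehyde gives the allylic alcohol as a racemate, which is resolved in step 3.

Step 3
Reactants: 4 rac-1-[3,5-dimethoxy-4-(triisopropylsilyloxy)phenyl]prop-2-en-1-ol
Product: 5 (S)-1-[3,5-dimethoxy-4-(triisopropylsilyloxy)phenyl]prop-2-en-1-ol
Conditions: Novozym 435 (immobilised Candida antarctica lipase B), vinyl acetate, tert-butyl methyl ether, 30 °C, run to just over half conversion; chromatography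
Reagents that add atoms: none
Why: Lipase-catalysed kinetic resolution by transesterification should acetylate the (R)-alcohol and leave (S)-5, whose enantiomeric purity rises as conversion passes one half, and this fixes C4 under neutral conditions that spare the acid-sensitive allylic benzylic alcohol.

Step 4
Reactants: 5 (S)-1-[3,5-dimethoxy-4-(triisopropylsilyloxy)phenyl]prop-2-en-1-ol; 6 methyl malonyl chloride (methyl 3-chloro-3-oxopropanoate)
Product: 7 methyl (S)-1-[3,5-dimethoxy-4-(triisopropylsilyloxy)phenyl]prop-2-en-1-yl malonate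
Conditions: pyridine, CH2Cl2, −20 to 0 °C
Reagents that add atoms: none
Why: Esterification of the secondary alcohol with an acid chloride and pyridine at low temperature acylates oxygen without touching the C4–O bond, so the configuration is kept and allylic transposition is avoided.

Step 5
Reactants: 7 methyl (S)-1-[3,5-dimethoxy-4-(triisopropylsilyloxy)phenyl]prop-2-en-1-yl malonate
Product: 8 methyl (S)-1-[3,5-dimethoxy-4-(triisopropylsilyloxy)phenyl]prop-2-en-1-yl 2-diazomalonate
Conditions: p-ABSA, Et3N, MeCN, 0 to 25 °C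
Reagents that add atoms: 4-acetamidobenzenesulfonyl azide (p-ABSA), CC(=O)Nc1ccc(cc1)S(=O)(=O)N=[N+]=[N-]
Why: Regitz diazo transfer onto the doubly activated methylene needs only triethylamine, which leaves the aryl silyl ether and the allylic ester alone.

Step 6
Reactants: 8 methyl (S)-1-[3,5-dimethoxy-4-(triisopropylsilyloxy)phenyl]prop-2-en-1-yl 2-diazomalonate
Product: 9 methyl (1R,4S,5S)-4-[3,5-dimethoxy-4-(triisopropylsilyloxy)phenyl]-2-oxo-3-oxabicyclo[3.1.0]hexane-1-carboxylate (aryl anti to the cyclopropane CH2)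
Conditions: Rh2(OAc)4 (1 mol %), CH2Cl2, 40 °C, slow addition of 8
Reagents that add atoms: none
Why: Intramolecular cyclopropanation by the rhodium carbenoid forms C1–C5 and C1–C6 and thereby the lactone ring and the cyclopropane together; the cis fusion is forced, and the aryl group at C4 should sit pseudo-equatorial in the envelope-like transition state, so the cyclopropane CH2 ends anti to it and C5 and C1 are set by C4.

Step 7
Reactants: 10 vanillin (4-hydroxy-3-methoxybenzaldehyde)
Product: 11 3-methoxy-4-(triisopropylsilyloxy)benzaldehyde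
Conditions: TIPSCl, imidazole, DMF, 25 °C
Reagents that add atoms: chlorotriisopropylsilane (TIPSCl), CC(C)[Si](Cl)(C(C)C)C(C)C
Why: The same phenol silylation gives an aldehyde partner with no acidic proton and with the protecting group that is removed together with the other one in the last step.

Step 8
Reactants: 9 methyl (1R,4S,5S)-4-[3,5-dimethoxy-4-(triisopropylsilyloxy)phenyl]-2-oxo-3-oxabicyclo[3.1.0]hexane-1-carboxylate; 11 3-methoxy-4-(triisopropylsilyloxy)benzaldehyde
Product: 14 methyl (1S,4S,5R,8R)-4-[3,5-dimethoxy-4-(triisopropylsilyloxy)phenyl]-8-[3-methoxy-4-(triisopropylsilyloxy)phenyl]-2-oxo-3,7-dioxabicyclo[3.3.0]octane-1-carboxylate, via iodomagnesium enolate 12 (not isolated), via iodomagnesium aldolate 13 (not isolated)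
Conditions: MgI2 (1.0 equiv), 11 (1.5 equiv), THF, 60 °C, sealed vessel
Reagents that add atoms: none
Why: MgI2, chelated by the two carbonyl groups on C1, activates the cyclopropane and iodide opens it by SN2 attack at the C6 methylene to give the chelated magnesium enolate 12, which adds reversibly to aldehyde 11 (C1–C8, aldolate 13) before the alkoxide oxygen displaces iodide at C6 (O7–C6) and returns MgI2. The closest known reaction type is the magnesium iodide promoted ring expansion of acceptor-activated cyclopropanes with imines and aldehydes, a sequence of homoconjugate opening, addition and ring closure. The tetrahydrofuran ring closes in the 5-exo-tet mode. C1 is set by the ring itself, because only the aldolate with the C8 arm cis to the iodomethyl arm on C5 can reach C6 and the reversible aldol step should funnel the other adducts through it to the cis-fused bicycle, and C8 is set in the same closure, where the aryl group should take the convex face away from the lactone ring. The step needs iodide to attack C6 and not the substituted C5, which the steric difference and the known homoconjugate additions to 2-oxo-3-oxabicyclo[3.1.0]hexane-1-carboxylates secure, and it needs the benzylic C4–O3 bond to stay intact, for which MgI2 is chosen as a weak Lewis acid at moderate temperature.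

Step 9
Reactants: 14 methyl (1S,4S,5R,8R)-4-[3,5-dimethoxy-4-(triisopropylsilyloxy)phenyl]-8-[3-methoxy-4-(triisopropylsilyloxy)phenyl]-2-oxo-3,7-dioxabicyclo[3.3.0]octane-1-carboxylate
Product: 16 (1S,4S,5R,8S)-4-[3,5-dimethoxy-4-(triisopropylsilyloxy)phenyl]-8-[3-methoxy-4-(triisopropylsilyloxy)phenyl]-3,7-dioxabicyclo[3.3.0]octan-2-one, via lithium carboxylate 15 (not isolated)
Conditions: LiCl, H2O (2 equiv), DMSO, 130 to 140 °C
Reagents that add atoms: none
Why: In this Krapcho dealkoxycarbonylation chloride removes the ester methyl group by SN2, carboxylate 15 loses CO2 and water protonates the lactone enolate at C1 on the only face the cis-fused bicycle allows, while the C8–O7 bond lies in the enolate plane so that beta-elimination is stereoelectronically disfavoured.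

Step 10
Reactants: 16 (1S,4S,5R,8S)-4-[3,5-dimethoxy-4-(triisopropylsilyloxy)phenyl]-8-[3-methoxy-4-(triisopropylsilyloxy)phenyl]-3,7-dioxabicyclo[3.3.0]octan-2-one
Product: 17 (1S,4S,5R,8S)-4-(4-hydroxy-3,5-dimethoxyphenyl)-8-(4-hydroxy-3-methoxyphenyl)-3,7-dioxabicyclo[3.3.0]octan-2-one (CNP0142585.1)
Conditions: TBAF, AcOH, THF, 0 °C
Reagents that add atoms: none
Why: Fluoride desilylation of the two aryl silyl ethers, buffered with acetic acid so that no free phenoxide builds up and opens a benzylic C–O bond through a quinone methide, touches no stereocentre.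

**Compound list**

1 | syringaldehyde | COc1cc(C=O)cc(OC)c1O | starting material
2 | 3,5-dimethoxy-4-(triisopropylsilyloxy)benzaldehyde | COc1cc(C=O)cc(OC)c1O[Si](C(C)C)(C(C)C)C(C)C | intermediate
3 | vinylmagnesium bromide | C=C[Mg]Br | starting material
4 | rac-1-[3,5-dimethoxy-4-(triisopropylsilyloxy)phenyl]prop-2-en-1-ol | C=CC(O)c1cc(OC)c(O[Si](C(C)C)(C(C)C)C(C)C)c(OC)c1 | intermediate
5 | (S)-1-[3,5-dimethoxy-4-(triisopropylsilyloxy)phenyl]prop-2-en-1-ol | C=C[C@@H](c1cc(OC)c(O[Si](C(C)C)(C(C)C)C(C)C)c(OC)c1)O | intermediate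
6 | methyl malonyl chloride | COC(=O)CC(=O)Cl | starting material
7 | methyl (S)-1-[3,5-dimethoxy-4-(triisopropylsilyloxy)phenyl]prop-2-en-1-yl malonate | C=C[C@@H](c1cc(OC)c(O[Si](C(C)C)(C(C)C)C(C)C)c(OC)c1)OC(=O)CC(=O)OC | intermediate
8 | methyl (S)-1-[3,5-dimethoxy-4-(triisopropylsilyloxy)phenyl]prop-2-en-1-yl 2-diazomalonate | C=C[C@@H](c1cc(OC)c(O[Si](C(C)C)(C(C)C)C(C)C)c(OC)c1)OC(=O)C(=[N+]=[N-])C(=O)OC | intermediate
9 | methyl (1R,4S,5S)-4-[3,5-dimethoxy-4-(triisopropylsilyloxy)phenyl]-2-oxo-3-oxabicyclo[3.1.0]hexane-1-carboxylate, aryl anti to the cyclopropane CH2 | COC(=O)[C@@]12C[C@@H]1[C@@H](c1cc(OC)c(O[Si](C(C)C)(C(C)C)C(C)C)c(OC)c1)OC2=O | intermediate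
10 | vanillin | COc1cc(C=O)ccc1O | starting material
11 | 3-methoxy-4-(triisopropylsilyloxy)benzaldehyde | COc1cc(C=O)ccc1O[Si](C(C)C)(C(C)C)C(C)C | intermediate
12 | iodomagnesium enolate of methyl 5-[3,5-dimethoxy-4-(triisopropylsilyloxy)phenyl]-4-(iodomethyl)-2-oxooxolane-3-carboxylate, iodomethyl and aryl trans (ring-opened 9) | COC(=O)C1=C(O[Mg]I)O[C@H](c2cc(OC)c(O[Si](C(C)C)(C(C)C)C(C)C)c(OC)c2)[C@H]1CI | intermediate
13 | iodomagnesium aldolate of 12 with 11: C8 alkoxide on the quaternary C1, C8 arm cis to the iodomethyl group | COc1cc([C@@H](O[Mg]I)[C@@]2(C(=O)OC)C(=O)O[C@H](c3cc(OC)c(O[Si](C(C)C)(C(C)C)C(C)C)c(OC)c3)[C@H]2CI)ccc1O[Si](C(C)C)(C(C)C)C(C)C | intermediate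
14 | methyl (1S,4S,5R,8R)-4-[3,5-dimethoxy-4-(triisopropylsilyloxy)phenyl]-8-[3-methoxy-4-(triisopropylsilyloxy)phenyl]-2-oxo-3,7-dioxabicyclo[3.3.0]octane-1-carboxylate | COc1cc([C@H]2OC[C@H]3[C@]2(C(=O)OC)C(=O)O[C@@H]3c2cc(OC)c(O[Si](C(C)C)(C(C)C)C(C)C)c(OC)c2)ccc1O[Si](C(C)C)(C(C)C)C(C)C | intermediate
15 | lithium (1S,4S,5R,8R)-4-[3,5-dimethoxy-4-(triisopropylsilyloxy)phenyl]-8-[3-methoxy-4-(triisopropylsilyloxy)phenyl]-2-oxo-3,7-dioxabicyclo[3.3.0]octane-1-carboxylate | COc1cc([C@H]2OC[C@H]3[C@]2(C(=O)[O-])C(=O)O[C@@H]3c2cc(OC)c(O[Si](C(C)C)(C(C)C)C(C)C)c(OC)c2)ccc1O[Si](C(C)C)(C(C)C)C(C)C.[Li+] | intermediate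
16 | (1S,4S,5R,8S)-4-[3,5-dimethoxy-4-(triisopropylsilyloxy)phenyl]-8-[3-methoxy-4-(triisopropylsilyloxy)phenyl]-3,7-dioxabicyclo[3.3.0]octan-2-one | COc1cc([C@H]2OC[C@H]3[C@@H]2C(=O)O[C@@H]3c2cc(OC)c(O[Si](C(C)C)(C(C)C)C(C)C)c(OC)c2)ccc1O[Si](C(C)C)(C(C)C)C(C)C | intermediate
17 | (1S,4S,5R,8S)-4-(4-hydroxy-3,5-dimethoxyphenyl)-8-(4-hydroxy-3-methoxyphenyl)-3,7-dioxabicyclo[3.3.0]octan-2-one | COc1cc([C@H]2OC[C@H]3[C@@H]2C(=O)O[C@@H]3c2cc(OC)c(O)c(OC)c2)ccc1O | target

**Count**

Total steps: 10. Longest linear sequence: 9 steps (steps 1 to 6, 8, 9 and 10, from syringaldehyde); step 7 is a one-step side branch.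

**Steps most likely to fail**

1. Step 8. What may go wrong: the aldol equilibrium between the stabilised enolate 12 and the electron-rich aldehyde may lie on the side of the components. Ring closure is then outrun by return to 9 or by iodide-mediated O-alkylation and demethylation of the ester, or the closure shows poor facial control at C8. The fallback carries C8 into the cyclopropane at the ketone oxidation level, so that no intermolecular C–C bond has to form and the ring fusion is fixed by the tether. It sets out from 5 and 11 and returns at 16.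
   - Alcohol 5 is acetylated (Ac2O, pyridine, DMAP) to (S)-1-[3,5-dimethoxy-4-(triisopropylsilyloxy)phenyl]prop-2-en-1-yl acetate F1.
   - The lithium enolate of F1 (LiHMDS, THF, −78 °C) adds to aldehyde 11 to give the beta-hydroxy ester F2.
   - Dess–Martin oxidation gives the beta-keto ester F3.
   - Oxidative radical cyclisation of F3 (Mn(OAc)3, Cu(OAc)2, AcOH), with the same facial preference as in step 6, gives the 1-aroyl cyclopropane-fused lactone F4.
   - A catalytic amount of MgI2 in warm THF triggers the Cloke–Wilson rearrangement of F4 to the fused 4,5-dihydrofuran F5, in which O7–C6 is made and C1=C8 is a double bond.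
   - Hydrogenation over Rh on Al2O3 adds hydrogen to C1 and C8 from the convex face and gives the C8 epimer of 16, F6, with the guaiacyl group on the concave face.
   - Acid equilibration at the benzylic ether carbon C8 (BF3·OEt2, CH2Cl2, 0 °C) should move the aryl group to the more stable convex position and give 16.

2. Step 6. What may go wrong: the electrophilic rhodium carbenoid may be diverted to the electron-rich aryl ring (aromatic substitution or ring expansion), or the two alkene faces may be poorly differentiated so that the syn isomer contaminates 9. The fallback sets out from 7 and returns at 9 without a diazo compound. Malonate 7 is cyclised oxidatively with Mn(OAc)3 and Cu(OAc)2 in AcOH at 50 to 60 °C. The malonyl radical closes the lactone ring 5-exo with the aryl group pseudo-equatorial, Cu(OAc)2 oxidises the primary radical and the enol closes the cyclopropane, which gives 9 directly; no new compound is made (F0).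

3. Step 9. What may go wrong: the aryl silyl groups may be lost in hot wet DMSO, after which a benzylic C–O bond can open through a para-quinone methide, or chloride may attack C4 and scramble that centre. The fallback sets out from 14 and returns at 16. The methyl ester is hydrolysed under neutral conditions with Me3SnOH (1,2-dichloroethane, 80 °C) to the carboxylic acid F7. This malonic-type acid is decarboxylated by gentle heating in toluene (90 to 100 °C), which again protonates C1 on the convex face and gives 16.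

**Further compounds**

F1 | step 8 | (S)-1-[3,5-dimethoxy-4-(triisopropylsilyloxy)phenyl]prop-2-en-1-yl acetate | C=C[C@@H](c1cc(OC)c(O[Si](C(C)C)(C(C)C)C(C)C)c(OC)c1)OC(C)=O
F2 | step 8 | (S)-1-[3,5-dimethoxy-4-(triisopropylsilyloxy)phenyl]prop-2-en-1-yl 3-hydroxy-3-[3-methoxy-4-(triisopropylsilyloxy)phenyl]propanoate, carbinol centre unassigned | C=C[C@@H](c1cc(OC)c(O[Si](C(C)C)(C(C)C)C(C)C)c(OC)c1)OC(=O)CC(O)c1ccc(O[Si](C(C)C)(C(C)C)C(C)C)c(OC)c1
F3 | step 8 | (S)-1-[3,5-dimethoxy-4-(triisopropylsilyloxy)phenyl]prop-2-en-1-yl 3-[3-methoxy-4-(triisopropylsilyloxy)phenyl]-3-oxopropanoate | C=C[C@@H](c1cc(OC)c(O[Si](C(C)C)(C(C)C)C(C)C)c(OC)c1)OC(=O)CC(=O)c1ccc(O[Si](C(C)C)(C(C)C)C(C)C)c(OC)c1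
F4 | step 8 | (1R,4S,5S)-4-[3,5-dimethoxy-4-(triisopropylsilyloxy)phenyl]-1-[3-methoxy-4-(triisopropylsilyloxy)benzoyl]-3-oxabicyclo[3.1.0]hexan-2-one | O=C(c1ccc(O[Si](C(C)C)(C(C)C)C(C)C)c(OC)c1)[C@@]12C[C@@H]1[C@@H](c1cc(OC)c(O[Si](C(C)C)(C(C)C)C(C)C)c(OC)c1)OC2=O
F5 | step 8 | (4S,5R)-4-[3,5-dimethoxy-4-(triisopropylsilyloxy)phenyl]-8-[3-methoxy-4-(triisopropylsilyloxy)phenyl]-3,7-dioxabicyclo[3.3.0]oct-1(8)-en-2-one | COc1cc(ccc1O[Si](C(C)C)(C(C)C)C(C)C)C1=C2C(=O)O[C@H](c3cc(OC)c(O[Si](C(C)C)(C(C)C)C(C)C)c(OC)c3)[C@H]2CO1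
F6 | step 8 | (1S,4S,5R,8R)-4-[3,5-dimethoxy-4-(triisopropylsilyloxy)phenyl]-8-[3-methoxy-4-(triisopropylsilyloxy)phenyl]-3,7-dioxabicyclo[3.3.0]octan-2-one (C8 epimer of 16) | COc1cc([C@@H]2OC[C@H]3[C@@H]2C(=O)O[C@@H]3c2cc(OC)c(O[Si](C(C)C)(C(C)C)C(C)C)c(OC)c2)ccc1O[Si](C(C)C)(C(C)C)C(C)C
F0 | step 6 | none | none
F7 | step 9 | (1S,4S,5R,8R)-4-[3,5-dimethoxy-4-(triisopropylsilyloxy)phenyl]-8-[3-methoxy-4-(triisopropylsilyloxy)phenyl]-2-oxo-3,7-dioxabicyclo[3.3.0]octane-1-carboxylic acid | COc1cc([C@H]2OC[C@H]3[C@]2(C(=O)O)C(=O)O[C@@H]3c2cc(OC)c(O[Si](C(C)C)(C(C)C)C(C)C)c(OC)c2)ccc1O[Si](C(C)C)(C(C)C)C(C)C
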